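## Retrosynthetic overview

1. Feature: the quinone is the only ring. Take C1 as the carbonyl flanked by C2 (OMe) and C6 (chain), and C4 as the other carbonyl. The oxygens on C2 and C4 are then meta to each other and the C15 acid chain sits on C6. This is the 5-alkylresorcinol pattern of a fatty-acyl-primed tetraketide, and only the C1 oxygen lies outside it.
2. Disconnection of C1=O: para-oxidation of 15-(3-hydroxy-5-methoxyphenyl)pentadecanoic acid. A carboxyl put back on C5 gives a 6-alkylresorcylate, where chelation separates the C4 hydroxyl from the C2 hydroxyl, and the C2 hydroxyl takes the methyl group.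
3. Disconnection of ring bond C5–C6 (key): intramolecular aldol and aromatisation of open-chain dimethyl 3,5,7-trioxodocosanedioate.
4. Disconnection of chain bond C6–C7 of that diester: the trianion of methyl 3,5-dioxohexanoate (from dehydroacetic acid) plus the imidazolide of hexadecanedioic acid monomethyl ester.
5. Ring order: one carbocycle, closed as the arene in step 6 and oxidised to the quinone in the last step.

Key step: step 6

Remark: the β-polycarbonyl compounds are drawn as keto tautomers although they will be largely enolised. The target has no stereocentre, so none has to be set.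

## Route

Step 1
Reactants: 1 hexadecanedioic acid
Product: 2 dimethyl hexadecanedioate
Conditions: MeOH, H2SO4 (cat.), reflux
Reagents that add atoms: methanol, CO
Why: Fischer esterification in excess methanol should drive both carboxyl groups to the ester and give one symmetrical, easily purified compound from which the two ends can be told apart.

Step 2
Reactants: 2 dimethyl hexadecanedioate
Product: 4 16-methoxy-16-oxohexadecanoic acid, via barium half-ester salt 3 (not isolated)
Conditions: Ba(OH)2 (0.5 equiv), MeOH, rt; then aq. HCl; residual 2 removed by base extraction and recycled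
Reagents that add atoms: barium hydroxide Ba(OH)2, [OH-].[OH-].[Ba+2]
Why: Half-saponification of a symmetrical diester, in which the barium salt of the half-ester is insoluble in methanol and drops out as it forms, so it is withdrawn from a second hydrolysis.

Step 3
Reactants: 4 16-methoxy-16-oxohexadecanoic acid
Product: 5 methyl 16-(1H-imidazol-1-yl)-16-oxohexadecanoate
Conditions: CDI (1.05 equiv), CH2Cl2, rt; brief ice-water wash, dry, concentrate
Reagents that add atoms: 1,1'-carbonyldiimidazole, O=C(n1ccnc1)n1ccnc1
Why: CDI activation of a carboxylic acid runs under neutral conditions that leave the methyl ester untouched, and the cold wash removes imidazole and surplus CDI, whose N–H and carbonyl would otherwise consume the trianion of step 5.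

Step 4
Reactants: 6 dehydroacetic acid
Product: 7 methyl 3,5-dioxohexanoate
Conditions: Mg(OMe)2 (2 equiv), MeOH, reflux; aq. HCl, 0 °C; distillation
Reagents that add atoms: magnesium methoxide Mg(OMe)2, C[O-].C[O-].[Mg+2]; methanol, CO
Why: Methanolysis of the enol lactone together with retro-Claisen loss of the 3-acetyl group as methyl acetate is a known degradation of dehydroacetic acid, and magnesium chelation of the tricarbonyl product stops further cleavage.

Step 5
Reactants: 7 methyl 3,5-dioxohexanoate; 5 methyl 16-(1H-imidazol-1-yl)-16-oxohexadecanoate
Product: 9 dimethyl 3,5,7-trioxodocosanedioate, via trilithium trienolate 8 (not isolated)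
Conditions: 7 (2.2 equiv), LiN(iPr)2 (6.7 equiv), THF, 0 °C; then 5 (1 equiv) in THF, −78 °C; AcOH, −78 °C; excess 7 removed under high vacuum
Reagents that add atoms: none
Why: Crossed Claisen C-acylation of a tricarbonyl trianion, in which the terminal CH2 carbanion is formed last and is by far the most nucleophilic site, so it alone attacks the acyl imidazolide, which at −78 °C reacts much faster than the remote methyl ester, while the second equivalent of 8 deprotonates the more acidic product and shields it from further attack.

Step 6
Reactants: 9 dimethyl 3,5,7-trioxodocosanedioate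
Product: 11 methyl 2,4-dihydroxy-6-(15-methoxy-15-oxopentadecyl)benzoate, via cyclic aldol adduct 10 (not isolated)
Conditions: K2CO3 (3 equiv), MeOH–CH2Cl2, rt; then HCl in MeOH, rt
Reagents that add atoms: none
Why: Carbonate converts 9 into its delocalised enolates, and C2, flanked by the ester and the C3 ketone, adds to the C7 ketone to give cyclic aldol 10 and so makes the bond that ends as ring bond C5–C6 of the quinone; the acid stage then expels water and the two remaining ring ketones enolise, so aromatisation makes the sequence irreversible. The closest known reaction type is the weak-base aldol aromatisation of 3,5,7-triketo esters to 6-alkyl-2,4-dihydroxybenzoates, the laboratory counterpart of tetraketide folding in alkylresorcylate biosynthesis. The single ring closes in the 6-(enolendo)-exo-trig mode, which is geometrically favourable for a six-membered enolate closure. The two stereocentres of 10 are transient and vanish on aromatisation, so no stereocontrol is needed. The step needs C2-to-C7 aldol closure to beat Claisen closure of C6 onto the C1 ester, O-cyclisation to a pyranone and aldol attack from the singly activated C8, and the substrate secures this because C7 is an unhindered dialkyl ketone and a far better electrophile than an ester locked in an enolised β-keto ester, because C4 and C6 reach a ketone only through four-membered rings, and because a weak base does not enolise C8. Methanolic carbonate is chosen over aqueous hydroxide because methoxide exchange at both esters is degenerate, whereas hydroxide would hydrolyse the remote ester and belongs to the strongly basic media in which Claisen closure of such esters competes, and the acid is added only once 9 is consumed so that acid-induced pyranone formation from the open chain cannot intervene.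

Step 7
Reactants: 11 methyl 2,4-dihydroxy-6-(15-methoxy-15-oxopentadecyl)benzoate
Product: 12 methyl 2-hydroxy-4-methoxy-6-(15-methoxy-15-oxopentadecyl)benzoate
Conditions: MeI (1.05 equiv), K2CO3 (1.1 equiv), acetone, reflux
Reagents that add atoms: iodomethane, CI
Why: Williamson O-methylation with one equivalent of MeI and a weak base should touch only the 4-hydroxyl, because the 2-hydroxyl is hydrogen-bonded to the ester carbonyl and is therefore less acidic and less nucleophilic, as is known for orsellinate-type esters.

Step 8
Reactants: 12 methyl 2-hydroxy-4-methoxy-6-(15-methoxy-15-oxopentadecyl)benzoate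
Product: 14 15-(3-hydroxy-5-methoxyphenyl)pentadecanoic acid, via resorcylic diacid 13 (not isolated)
Conditions: KOH (excess), 1,4-dioxane–H2O, reflux, argon; then conc. HCl to pH 1, reflux
Reagents that add atoms: potassium hydroxide KOH, [OH-].[K+]
Why: Alkaline hydrolysis of both methyl esters is followed by acid-promoted protodecarboxylation, which is easy because the carboxyl-bearing ring carbon is ortho to OH and para to OMe and so is readily protonated (the acid behaves as the enol of a β-keto acid), while the aliphatic acid and the aryl methyl ether are inert.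

Step 9
Reactants: 14 15-(3-hydroxy-5-methoxyphenyl)pentadecanoic acid
Product: 15 15-(5-methoxy-3,6-dioxocyclohexa-1,4-dien-1-yl)pentadecanoic acid (target)
Conditions: (KSO3)2NO (Fremy's salt, 2.5 equiv), aq. KH2PO4, acetone, rt
Reagents that add atoms: potassium nitrosodisulfonate (KSO3)2NO, [K+].[K+].[O]N(S(=O)(=O)[O-])S(=O)(=O)[O-]
Why: Teuber oxidation, in which one equivalent of (KSO3)2NO removes the phenolic hydrogen and a second delivers oxygen to the free para carbon between OMe and chain, and loss of HN(SO3K)2 gives the 1,4-quinone, as is known for 3-methoxy-5-alkylphenols.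

## Compound list

1 | hexadecanedioic acid | OC(=O)CCCCCCCCCCCCCCC(=O)O | starting material
2 | dimethyl hexadecanedioate | COC(=O)CCCCCCCCCCCCCCC(=O)OC | intermediate
3 | barium bis(16-methoxy-16-oxohexadecanoate), Ba(O2C(CH2)14CO2Me)2 | [Ba+2].COC(=O)CCCCCCCCCCCCCCC(=O)[O-].COC(=O)CCCCCCCCCCCCCCC(=O)[O-] | intermediate
4 | 16-methoxy-16-oxohexadecanoic acid | COC(=O)CCCCCCCCCCCCCCC(=O)O | intermediate
5 | methyl 16-(1H-imidazol-1-yl)-16-oxohexadecanoate | COC(=O)CCCCCCCCCCCCCCC(=O)n1ccnc1 | intermediate
6 | dehydroacetic acid (3-acetyl-4-hydroxy-6-methyl-2H-pyran-2-one) | CC(=O)C1=C(O)C=C(C)OC1=O | starting material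
7 | methyl 3,5-dioxohexanoate | COC(=O)CC(=O)CC(C)=O | intermediate
8 | trilithium trienolate of methyl 3,5-dioxohexanoate, Li3(C7H7O4) | [Li+].[Li+].[Li+].COC([O-])=CC([O-])=CC([O-])=C | intermediate
9 | dimethyl 3,5,7-trioxodocosanedioate | COC(=O)CC(=O)CC(=O)CC(=O)CCCCCCCCCCCCCCC(=O)OC | intermediate
10 | methyl 2-hydroxy-2-(15-methoxy-15-oxopentadecyl)-4,6-dioxocyclohexane-1-carboxylate (mixture of diastereomers and enol tautomers) | COC(=O)C1C(=O)CC(=O)CC1(O)CCCCCCCCCCCCCCC(=O)OC | intermediate
11 | methyl 2,4-dihydroxy-6-(15-methoxy-15-oxopentadecyl)benzoate | COC(=O)c1c(O)cc(O)cc1CCCCCCCCCCCCCCC(=O)OC | intermediate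
12 | methyl 2-hydroxy-4-methoxy-6-(15-methoxy-15-oxopentadecyl)benzoate | COC(=O)c1c(O)cc(OC)cc1CCCCCCCCCCCCCCC(=O)OC | intermediate
13 | 2-(14-carboxytetradecyl)-6-hydroxy-4-methoxybenzoic acid | OC(=O)c1c(O)cc(OC)cc1CCCCCCCCCCCCCCC(=O)O | intermediate
14 | 15-(3-hydroxy-5-methoxyphenyl)pentadecanoic acid | COc1cc(O)cc(CCCCCCCCCCCCCCC(=O)O)c1 | intermediate
15 | 15-(5-methoxy-3,6-dioxocyclohexa-1,4-dien-1-yl)pentadecanoic acid | COC1=CC(=O)C=C(CCCCCCCCCCCCCCC(=O)O)C1=O | target

Total step count: 9
Longest linear sequence: 8 (steps 1, 2, 3, 5, 6, 7, 8, 9; step 4 is the one-step branch)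

## Steps most likely to fail

**Step 6.** Closure may go through the wrong atom pair, either Claisen attack of C6 on the C1 ester or O-cyclisation to a pyranone. The chain may also fragment by retro-Claisen cleavage before it closes.

Fallback (sets out from 4, comes back at 11): the ring is built by Michael–Dieckmann annulation and then dehydrogenated, so no open triketone has to fold.
- The free acid of 4 is reduced chemoselectively with BH3·SMe2 to methyl 16-hydroxyhexadecanoate F1.
- Swern oxidation gives methyl 16-oxohexadecanoate F2.
- Wittig olefination with 1-(triphenylphosphoranylidene)propan-2-one gives methyl (E)-18-oxononadec-16-enoate F3.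
- Dimethyl malonate and NaOMe in refluxing MeOH add to the enone and close the ring to methyl 2-hydroxy-6-(15-methoxy-15-oxopentadecyl)-4-oxocyclohex-2-ene-1-carboxylate F4. It is racemic and its stereocentres are lost in the next operation.
- Br2 in DMF (0 °C, then 80 °C) aromatises it to 11.

**Step 5.** Trianion formation may be incomplete, or the α-CH2 of the acyl donor may protonate the trianion. The trianion may also attack the remote ester, or the long-chain donor may precipitate at low temperature.

Fallback (sets out from 5, comes back at 9): the C1–C3 β-keto ester is masked as a dioxinone, so only a dianion is needed.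
- Commercial 2,2,6-trimethyl-4H-1,3-dioxin-4-one is deprotonated with LiN(iPr)2 and acetylated with acetyl chloride to 2,2-dimethyl-6-(2-oxopropyl)-4H-1,3-dioxin-4-one F5.
- Its dianion (LiN(iPr)2, 2 equiv, THF, −78 °C) is acylated at the terminal methyl by 5 to methyl 19-(2,2-dimethyl-4-oxo-4H-1,3-dioxin-6-yl)-16,18-dioxononadecanoate F6.
- Heating F6 with MeOH in toluene at 110 °C (sealed vessel) expels acetone by retro-[4+2] cleavage.
- The resulting acylketene, methyl 16,18,20,22-tetraoxodocos-21-enoate F7, is trapped by MeOH to give 9.

**Step 9.** The para carbon is flanked on both sides, so oxidation may be slow or may divert to ortho-oxidation and radical coupling. The fatty acid may also dissolve poorly in the aqueous medium.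

Fallback (sets out from 14, comes back at 15): the para oxygen is installed by formylation and Baeyer–Villiger oxidation on the symmetrical dimethyl ether, where the two reactive sites next to the chain are equivalent. The quinone is then released by oxidative demethylation.
- Exhaustive methylation of 14 (excess MeI, K2CO3, DMF) gives methyl 15-(3,5-dimethoxyphenyl)pentadecanoate F8.
- Vilsmeier–Haack formylation (POCl3, DMF) goes para to one methoxy group and ortho to the other, giving methyl 15-(2-formyl-3,5-dimethoxyphenyl)pentadecanoate F9.
- mCPBA brings about aryl migration to methyl 15-(2-formyloxy-3,5-dimethoxyphenyl)pentadecanoate F10.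
- KOH in aqueous MeOH cleaves the formate and the methyl ester to 15-(2-hydroxy-3,5-dimethoxyphenyl)pentadecanoic acid F11.
- (NH4)2Ce(NO3)6 in MeCN–H2O oxidises the 4-methoxyphenol unit to 15.

## Further compounds

F1 | step 6 | methyl 16-hydroxyhexadecanoate | COC(=O)CCCCCCCCCCCCCCCO
F2 | step 6 | methyl 16-oxohexadecanoate | COC(=O)CCCCCCCCCCCCCCC=O
F3 | step 6 | methyl (E)-18-oxononadec-16-enoate | COC(=O)CCCCCCCCCCCCCC/C=C/C(C)=O
F4 | step 6 | methyl 2-hydroxy-6-(15-methoxy-15-oxopentadecyl)-4-oxocyclohex-2-ene-1-carboxylate (racemic, relative configuration not controlled) | COC(=O)C1C(CCCCCCCCCCCCCCC(=O)OC)CC(=O)C=C1O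
F5 | step 5 | 2,2-dimethyl-6-(2-oxopropyl)-4H-1,3-dioxin-4-one | CC(=O)CC1=CC(=O)OC(C)(C)O1
F6 | step 5 | methyl 19-(2,2-dimethyl-4-oxo-4H-1,3-dioxin-6-yl)-16,18-dioxononadecanoate | COC(=O)CCCCCCCCCCCCCCC(=O)CC(=O)CC1=CC(=O)OC(C)(C)O1
F7 | step 5 | methyl 16,18,20,22-tetraoxodocos-21-enoate (acylketene) | COC(=O)CCCCCCCCCCCCCCC(=O)CC(=O)CC(=O)C=C=O
F8 | step 9 | methyl 15-(3,5-dimethoxyphenyl)pentadecanoate | COC(=O)CCCCCCCCCCCCCCc1cc(OC)cc(OC)c1
F9 | step 9 | methyl 15-(2-formyl-3,5-dimethoxyphenyl)pentadecanoate | COC(=O)CCCCCCCCCCCCCCc1cc(OC)cc(OC)c1C=O
F10 | step 9 | methyl 15-(2-formyloxy-3,5-dimethoxyphenyl)pentadecanoate | COC(=O)CCCCCCCCCCCCCCc1cc(OC)cc(OC)c1OC=O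
F11 | step 9 | 15-(2-hydroxy-3,5-dimethoxyphenyl)pentadecanoic acid | OC(=O)CCCCCCCCCCCCCCc1cc(OC)cc(OC)c1O
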